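Letter the ring carbons in the order of the target SMILES: a (C-henicosyl), b (C–OH), c (C=O), d (C–CH3), e (C–OH), f (C=O). In its other quinone tautomer the six-membered ring is a maleoyl unit b–c=d–e (b, e carbonyl; c oxygenated) closed by an oxygenated two-carbon unit f–a. The key step exploits this: a five-membered maleoylcobalt complex, made from 3-methoxy-4-methylcyclobutenedione, takes up 1-ethoxytricos-1-yne and forms bonds a–b and e–f in one operation, building the fully substituted quinone ring with every substituent in place; polarity matching sets the 2,5-dioxygenation. Hydrolysis of both vinylogous esters then gives the target.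

Key step: step 4

Remark: the target has no stereocentre and is a 2,5-dihydroxy-1,4-benzoquinone whose two enol–quinone tautomers are one compound, so the tautomer the route delivers (carbonyl groups at b and e) equals the drawn one (carbonyl groups at c and f); dimethyl squarate, henicosan-1-ol, ethoxyacetylene and ClCo(PPh3)3 are taken as commercial.

Step 1
Reactants: 1 dimethyl squarate (3,4-dimethoxycyclobut-3-ene-1,2-dione)
Product: 3 3-methoxy-4-methylcyclobut-3-ene-1,2-dione, via hydroxycyclobutenone 2 (not isolated)
Conditions: MeLi (1.05 equiv), THF, −78 °C; then 12 M HCl, CH2Cl2, 0 °C to rt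
Reagents that add atoms: MeLi, C[Li]; water (from the aqueous acid, supplies the new carbonyl oxygen), O
Why: 1,2-Addition of MeLi to one of the two equivalent carbonyl groups gives racemic carbinol 2 (its stereocentre is formed without control and destroyed at once), and acid-promoted allylic ionisation, capture of water at the methoxy-bearing terminus and loss of methanol then unveil the 1,2-dione (organolithium addition and acid rearrangement of a squarate ester to a semisquarate).

Step 2
Reactants: 3 3-methoxy-4-methylcyclobut-3-ene-1,2-dione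
Product: 5 chloro(dimethylglyoxime)(pyridine)(2-methoxy-3-methylmaleoyl)cobalt, via bisphosphine complex 4 (not isolated)
Conditions: ClCo(PPh3)3 (1.0 equiv), PhH, rt, Ar; then dimethylglyoxime (1.1 equiv), pyridine, rt
Reagents that add atoms: ClCo(PPh3)3, Cl[Co-3]([P+](c1ccccc1)(c1ccccc1)c1ccccc1)([P+](c1ccccc1)(c1ccccc1)c1ccccc1)[P+](c1ccccc1)(c1ccccc1)c1ccccc1; dimethylglyoxime, CC(=NO)C(C)=NO; pyridine, c1ccncc1
Why: Oxidative addition of monovalent cobalt into the strained C(=O)–C(=O) bond gives the five-membered diacyl metallacycle of trivalent cobalt 4, and exchange of the two phosphines for the chelating dioxime and pyridine should give the air-stable octahedral complex 5 (C–C bond activation of a cyclobutenedione, then ligand substitution).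

Step 3
Reactants: 6 henicosan-1-ol; 7 ethoxyacetylene
Product: 9 1-ethoxytricos-1-yne, via henicosyl triflate 8 (not isolated)
Conditions: 6, Tf2O, 2,6-lutidine, CH2Cl2, 0 °C; crude 8 added to 7/n-BuLi, THF, −78 °C to rt; base-washed silica
Reagents that add atoms: none
Why: A primary triflate is reactive enough for SN2 alkylation of the weakly nucleophilic lithium ethoxyacetylide in THF without a polar cosolvent (O-triflation followed by acetylide alkylation), and the ynol ether should survive a non-acidic work-up.

Step 4
Reactants: 5 chloro(dimethylglyoxime)(pyridine)(2-methoxy-3-methylmaleoyl)cobalt; 9 1-ethoxytricos-1-yne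
Product: 10 2-ethoxy-3-henicosyl-5-methoxy-6-methylcyclohexa-2,5-diene-1,4-dione
Conditions: SnCl4 (0.3 equiv) premixed with 5, CH2Cl2, −20 °C; then 9 (1.5 equiv), −20 °C to rt; air, silica filtration
Reagents that add atoms: none
Why: SnCl4 chelates the methoxy oxygen on c and the oxygen of acyl carbon b in the cobaltacycle Co–b(=O)–c(OMe)=d(Me)–e(=O), so that b (the more electrophilic acyl carbon in any case, because e is a vinylogous ester carbonyl) is attacked by the nucleophilic henicosyl-bearing carbon a of the ynol ether; the ethoxy-bearing carbon f passes onto cobalt (net insertion of the alkyne into the Co–b bond to a seven-membered cobaltacycle) and reductive elimination joins f to acyl carbon e and releases monovalent cobalt. The closest known reaction type is the cobalt-mediated benzoquinone synthesis from maleoylcobalt complexes and alkynes under Lewis acid catalysis. The six-membered carbocycle is closed as a formal [4+2] annulation, its last bond arising by C(sp2)–C(acyl) reductive elimination from the seven-membered metallacycle. No stereocentre is formed. The step needs head-to-tail regioselectivity (a bonded to b and f to e, which gives the 2,5- and not the 2,6-dioxygenated quinone), and the matched polarity of the ynol ether and the chelation-activated acyl group should secure it. The acid-labile ynol ether is spared by adding it last, at low temperature, to the pre-formed complex of 5 and SnCl4.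

Step 5
Reactants: 10 2-ethoxy-3-henicosyl-5-methoxy-6-methylcyclohexa-2,5-diene-1,4-dione
Product: 11 2,5-dihydroxy-3-henicosyl-6-methylcyclohexa-2,5-diene-1,4-dione (target)
Conditions: 2 M aq NaOH, EtOH/THF, 60 °C, N2; then 2 M HCl
Reagents that add atoms: NaOH, [Na+].[OH-]
Why: Both alkoxy groups are vinylogous esters, so hydroxide should replace them by conjugate addition–elimination and acidification of the dianion gives the 2,5-dihydroxy-1,4-benzoquinone (vinylogous ester saponification, the usual end-game for embelin-type quinones).

Compound list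
1 | dimethyl squarate (3,4-dimethoxycyclobut-3-ene-1,2-dione) | COC1=C(OC)C(=O)C1=O | starting material
2 | 4-hydroxy-2,3-dimethoxy-4-methylcyclobut-2-en-1-one (racemic, not isolated) | COC1=C(OC)C(C)(O)C1=O | intermediate
3 | 3-methoxy-4-methylcyclobut-3-ene-1,2-dione | COC1=C(C)C(=O)C1=O | intermediate
4 | chlorobis(triphenylphosphine)(2-methoxy-3-methylmaleoyl)cobalt, CoCl(PPh3)2[C(=O)C(OMe)=C(Me)C(=O)] (not isolated) | COC1=C(C)C(=O)[Co-2](Cl)([P+](c2ccccc2)(c2ccccc2)c2ccccc2)([P+](c2ccccc2)(c2ccccc2)c2ccccc2)C1=O | intermediate
5 | chloro(dimethylglyoxime)(pyridine)(2-methoxy-3-methylmaleoyl)cobalt, CoCl(C4H8N2O2)(C5H5N)[C(=O)C(OMe)=C(Me)C(=O)] | COC1=C(C)C(=O)[Co-3]2(Cl)([n+]3ccccc3)([N+](O)=C(C)C(C)=[N+]2O)C1=O | intermediate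
6 | henicosan-1-ol | CCCCCCCCCCCCCCCCCCCCCO | starting material
7 | ethoxyacetylene (ethoxyethyne) | CCOC#C | starting material
8 | henicosyl trifluoromethanesulfonate (not isolated) | CCCCCCCCCCCCCCCCCCCCCOS(=O)(=O)C(F)(F)F | intermediate
9 | 1-ethoxytricos-1-yne | CCCCCCCCCCCCCCCCCCCCCC#COCC | intermediate
10 | 2-ethoxy-3-henicosyl-5-methoxy-6-methylcyclohexa-2,5-diene-1,4-dione | CCCCCCCCCCCCCCCCCCCCCC1=C(OCC)C(=O)C(C)=C(OC)C1=O | intermediate
11 | 2,5-dihydroxy-3-henicosyl-6-methylcyclohexa-2,5-diene-1,4-dione | CCCCCCCCCCCCCCCCCCCCCC1=C(O)C(=O)C(C)=C(O)C1=O | target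

Total step count: 5
Longest linear sequence: 4 steps (steps 1, 2, 4 and 5, from dimethyl squarate)

Steps most likely to fail

Step 4: the alkyne may enter the cobaltacycle in the reverse orientation, or the Lewis acid may consume the ynol ether before annulation. The fallback gives up the annulation for oxidation of a ready-made arene; it sets out from triflate 8 and comes back to the route at target 11. 1,2,4,5-Tetramethoxy-3-methylbenzene F1 is made from commercial 1,2,4,5-tetramethoxybenzene (n-BuLi, TMEDA, THF, then MeI). F1 is lithiated at its one free ring position (n-BuLi, TMEDA, THF, 0 °C) and alkylated with 8 to give 1-henicosyl-2,3,5,6-tetramethoxy-4-methylbenzene F2. (NH4)2Ce(NO3)6 in MeCN/THF/H2O at 0 °C should oxidise F2 to 3-henicosyl-2,5-dimethoxy-6-methylcyclohexa-2,5-diene-1,4-dione F3, and the conditions of step 5 then convert F3 into 11.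

Step 3: elimination from the long-chain triflate or thermal decay of lithium ethoxyacetylide may outrun the alkylation. The fallback installs the oxygen after the C–C bond instead of before; it sets out from triflate 8 and comes back at target 11. Triflate 8 is alkylated with the more robust LiC≡CH·H2NCH2CH2NH2 (THF, 0 °C to rt) to tricos-1-yne F4. Deprotonation (n-BuLi) and oxidation of the acetylide with LiOOt-Bu (from t-BuOOH and LiN(SiMe3)2, THF, −78 to 0 °C) gives lithium tricos-1-yn-1-olate F5, which is O-silylated with i-Pr3SiOTf to triisopropyl(tricos-1-yn-1-yloxy)silane F6. F6 takes the place of 9 in step 4 with complex 5 and should give 3-henicosyl-5-methoxy-6-methyl-2-(triisopropylsilyloxy)cyclohexa-2,5-diene-1,4-dione F7, whose silyl and methyl groups fall to the conditions of step 5 to give 11.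

Step 5: after the first exchange the oxido-quinone anion is electron-rich, so the second hydrolysis may stall, and prolonged hot base may degrade the hydroxyquinone by ring contraction or oxidative cleavage. The fallback cleaves the ethers at the aromatic oxidation level; it sets out from 10 and comes back at 11. Na2S2O4 (THF/H2O, rt) reduces 10 to 2-ethoxy-3-henicosyl-5-methoxy-6-methylbenzene-1,4-diol F8. BBr3 (CH2Cl2, −78 °C to rt) cleaves both aryl alkyl ethers to 3-henicosyl-6-methylbenzene-1,2,4,5-tetrol F9, which should oxidise in air on work-up to 11.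

Further compounds
F1 | step 4 | 1,2,4,5-tetramethoxy-3-methylbenzene | COc1cc(OC)c(OC)c(C)c1OC
F2 | step 4 | 1-henicosyl-2,3,5,6-tetramethoxy-4-methylbenzene | CCCCCCCCCCCCCCCCCCCCCc1c(OC)c(OC)c(C)c(OC)c1OC
F3 | step 4 | 3-henicosyl-2,5-dimethoxy-6-methylcyclohexa-2,5-diene-1,4-dione | CCCCCCCCCCCCCCCCCCCCCC1=C(OC)C(=O)C(C)=C(OC)C1=O
F4 | step 3 | tricos-1-yne | CCCCCCCCCCCCCCCCCCCCCC#C
F5 | step 3 | lithium tricos-1-yn-1-olate | CCCCCCCCCCCCCCCCCCCCCC#CO[Li]
F6 | step 3 | triisopropyl(tricos-1-yn-1-yloxy)silane | CCCCCCCCCCCCCCCCCCCCCC#CO[Si](C(C)C)(C(C)C)C(C)C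
F7 | step 3 | 3-henicosyl-5-methoxy-6-methyl-2-(triisopropylsilyloxy)cyclohexa-2,5-diene-1,4-dione | CCCCCCCCCCCCCCCCCCCCCC1=C(O[Si](C(C)C)(C(C)C)C(C)C)C(=O)C(C)=C(OC)C1=O
F8 | step 5 | 2-ethoxy-3-henicosyl-5-methoxy-6-methylbenzene-1,4-diol | CCCCCCCCCCCCCCCCCCCCCc1c(OCC)c(O)c(C)c(OC)c1O
F9 | step 5 | 3-henicosyl-6-methylbenzene-1,2,4,5-tetrol | CCCCCCCCCCCCCCCCCCCCCc1c(O)c(O)c(C)c(O)c1O
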